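## Retrosynthetic overview
1. C9–C10 is cut last. A bicyclic bromide (C1–C9) is joined to an (E,E)-dienylzinc (C10–C14, Ph) by sp3–sp2 Negishi coupling, so the diene never meets O2, cobalt hydride or divalent palladium.
2. Both rings close in one operation from an acyclic hydroperoxy vinyl carbinol. O–C3 closes the 1,2-dioxane first; CO then supplies C1, and C1–O4 closes the γ-lactone second, within the same palladium cycle. C3 is set here.
3. C6–OOH comes from cobalt/O2/silane hydroperoxidation of a 1,1-disubstituted alkene.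
4. C4–C5 and the C4 centre come from a copper–bis(oxazoline) pyruvate ene reaction, and the ester is then turned into the vinyl group. C8 comes from (R)-3-bromo-2-methylpropan-1-ol.
5. The dienyl unit comes from phenylacetaldehyde by E-selective Wittig reaction, Corey–Fuchs/MeI and syn-hydrozirconation.

Assumption: chain numbering runs from C1 (lactone C=O) to C14 (benzylic CH2), and the given SMILES is read as (3R,4R,6R,8S,10E,12E).

## Route

Step 1
Reactants: 1 (R)-3-bromo-2-methylpropan-1-ol; 2 isopropenylmagnesium bromide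
Product: 4 (R)-5-bromo-2,4-dimethylpent-1-ene, via bromo triflate 3 (not isolated)
Conditions: n-BuLi (1.0 equiv), Et2O, −78 °C; Tf2O (1.05 equiv), −78 °C; then CuBr·SMe2 (10 mol%), 2 (1.3 equiv in THF), −78 → 0 °C
Reagents that add atoms: triflic anhydride, O=S(=O)(OS(=O)(=O)C(F)(F)F)C(F)(F)F (its CF3SO2 group sits in 3 only and leaves again)
Why: Copper-catalysed Grignard cross-coupling (Kochi type) occurs at the primary triflate, which is far more reactive than the primary bromide, and the C8 centre comes unchanged from 1 because no bond to it is touched.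

Step 2
Reactants: 4 (R)-5-bromo-2,4-dimethylpent-1-ene; 5 methyl pyruvate
Product: 6 methyl (2R,6R)-7-bromo-2-hydroxy-2,6-dimethyl-4-methylideneheptanoate
Conditions: Cu(SbF6)2·(R,R)-t-Bu-box (10 mol%), CH2Cl2, 40 °C, 48 h
Reagents that add atoms: none
Why: This is a catalytic enantioselective carbonyl-ene reaction in which pyruvate chelates square-planar divalent copper and the (R,R)-ligand leaves only the Re face of the ketone open (the (S,S)-complex is known to give (S)-hydroxy esters), so C4 is set as R under catalyst control; hydrogen is taken mainly from the unhindered methyl group, and the minor C6=C7 isomer is carried along because it gives the same C6 radical in step 4.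

Step 3
Reactants: 6 methyl (2R,6R)-7-bromo-2-hydroxy-2,6-dimethyl-4-methylideneheptanoate
Product: 8 (3R,7R)-8-bromo-3,7-dimethyl-5-methylideneoct-1-en-3-ol, via hydroxy aldehyde 7 (not isolated)
Conditions: i-Bu2AlH (2.2 equiv), toluene, −78 °C; then Ph3P=CH2 (3 equiv, from Ph3PCH3Br and KN(SiMe3)2), THF, −78 °C → rt
Reagents that add atoms: methyltriphenylphosphonium bromide, C[P+](c1ccccc1)(c1ccccc1)c1ccccc1.[Br-]
Why: Partial ester reduction through the chelated aluminium hemiacetal followed by Wittig methylenation in the same flask avoids handling the α-hydroxy aldehyde, and C4 and C8 are not touched.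

Step 4
Reactants: 8 (3R,7R)-8-bromo-3,7-dimethyl-5-methylideneoct-1-en-3-ol
Product: 10 (3R,5R,7R)-8-bromo-5-hydroperoxy-3,5,7-trimethyloct-1-en-3-ol, via triethylsilyl peroxide 9 (not isolated)
Conditions: Co(thd)2 (5 mol%), Et3SiH (2 equiv), O2 (1 atm), ClCH2CH2Cl, rt; then MeOH, PPTS (10 mol%), 0 °C
Reagents that add atoms: dioxygen, O=O; triethylsilane, CC[SiH](CC)CC (its silyl group sits in 9 only, and its hydrogen becomes part of the new C6 methyl group)
Why: In this Mukaiyama–Isayama hydroperoxysilylation the cobalt hydride transfers hydrogen to the electron-rich 1,1-disubstituted alkene faster than to the vinyl group on the carbinol carbon, and O2 traps the planar tertiary C6 radical without facial control, so 10 (C6 R) forms about 1:1 with its C6 epimer and is separated by chromatography here (or, if inseparable, at 11).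

Step 5 (key step)
Reactants: 10 (3R,5R,7R)-8-bromo-5-hydroperoxy-3,5,7-trimethyloct-1-en-3-ol
Product: 11 (3R,4aR,7aR)-3-[(2R)-3-bromo-2-methylpropyl]-3,4a-dimethyl-3,4,4a,7a-tetrahydrofuro[3,2-c][1,2]dioxin-6(7H)-one
Conditions: Pd(OAc)2 (10 mol%), p-benzoquinone (2 equiv), CO (1 atm), AcOH–THF 1:4, 23 °C
Reagents that add atoms: carbon monoxide, [C-]#[O+]
Why: Proposed new method: divalent palladium binds the monosubstituted vinyl group, the tertiary hydroperoxide attacks C3 in a 6-exo chair (C4-Me, the C6 side chain and the palladium-bound vinyl group equatorial, C4-OH axial because quaternary C6 already forces one alkyl group axial), CO inserts into the primary C2–Pd bond faster than β-hydride elimination, and the axial C4-OH, which is gauche to the acyl-palladium only in the (3R) adduct, closes the cis-fused lactone while benzoquinone reoxidises zerovalent palladium, so the reversible peroxypalladation drains through the (3R) isomer; the closest known reaction types are the palladium-catalysed oxycarbonylation–lactonisation of alk-4-ene-1,3-diols to cis-fused bicyclic lactones and the palladium-catalysed 6-exo cyclisation of unsaturated tertiary hydroperoxides to 1,2-dioxanes.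

Step 6
Reactants: 12 phenylacetaldehyde; 13 2-(triphenylphosphoranylidene)propanal
Product: 14 (2E)-2-methyl-4-phenylbut-2-enal
Conditions: toluene, 80 °C
Reagents that add atoms: none
Why: Wittig olefination with a stabilised ylide gives the E-trisubstituted enal and so sets the C12=C13 geometry.

Step 7
Reactants: 14 (2E)-2-methyl-4-phenylbut-2-enal
Product: 15 [(2E)-5,5-dibromo-3-methylpenta-2,4-dien-1-yl]benzene
Conditions: CBr4 (1.5 equiv), PPh3 (3 equiv), CH2Cl2, 0 °C
Reagents that add atoms: carbon tetrabromide, BrC(Br)(Br)Br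
Why: The first stage of the Corey–Fuchs sequence (Ramirez dibromoolefination) runs under neutral conditions that do not move or isomerise the C12=C13 alkene.

Step 8
Reactants: 15 [(2E)-5,5-dibromo-3-methylpenta-2,4-dien-1-yl]benzene
Product: 17 [(2E)-3-methylhex-2-en-4-yn-1-yl]benzene, via lithium acetylide 16 (not isolated)
Conditions: n-BuLi (2.1 equiv), THF, −78 °C; then MeI (3 equiv), −78 °C → rt
Reagents that add atoms: iodomethane, CI
Why: In the second Corey–Fuchs stage, bromine–lithium exchange and rearrangement give the lithium acetylide, which is methylated in situ, and at −78 °C this outruns deprotonation of the benzylic/allylic CH2.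

Step 9
Reactants: 17 [(2E)-3-methylhex-2-en-4-yn-1-yl]benzene; 11 bicyclic bromide
Product: 20 target, via dienylzirconocene chloride 18 (not isolated), via dienylzinc bromide 19 (not isolated)
Conditions: 17 (1.6 equiv), Cp2ZrHCl (1.5 equiv), THF, rt; ZnBr2 (1.5 equiv), 0 °C; then 11, PdCl2(NHC)(3-chloropyridine) (5 mol%, NHC = 1,3-bis(2,6-diisopropylphenyl)imidazol-2-ylidene), LiBr, THF–NMP 2:1, rt → 40 °C
Reagents that add atoms: zirconocene chloride hydride, [H][Zr](Cl)(C1C=CC=C1)C1C=CC=C1 (its Zr fragment sits in 18 only, and only its hydrogen stays in 20); zinc bromide, Br[Zn]Br (in 19 only)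
Why: Syn-hydrozirconation puts zirconium on the less hindered, methyl-bearing alkyne carbon and sets 10E, and transmetalation to zinc followed by alkyl–alkenyl Negishi coupling proceeds with retention of alkene geometry under phosphine-free, near-ambient conditions that spare the lactone and the O–O bond and touch no stereocentre.

## Compound list
1 | (R)-3-bromo-2-methylpropan-1-ol | BrC[C@H](C)CO | starting material
2 | isopropenylmagnesium bromide | CC(=C)[Mg]Br | starting material
3 | (R)-3-bromo-2-methylpropyl trifluoromethanesulfonate | BrC[C@H](C)COS(=O)(=O)C(F)(F)F | intermediate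
4 | (R)-5-bromo-2,4-dimethylpent-1-ene | BrC[C@H](C)CC(C)=C | intermediate
5 | methyl pyruvate | CC(=O)C(=O)OC | starting material
6 | methyl (2R,6R)-7-bromo-2-hydroxy-2,6-dimethyl-4-methylideneheptanoate | BrC[C@H](C)CC(=C)C[C@@](C(=O)OC)(C)O | intermediate
7 | (2R,6R)-7-bromo-2-hydroxy-2,6-dimethyl-4-methylideneheptanal | BrC[C@H](C)CC(=C)C[C@@](C=O)(C)O | intermediate
8 | (3R,7R)-8-bromo-3,7-dimethyl-5-methylideneoct-1-en-3-ol | BrC[C@H](C)CC(=C)C[C@@](C=C)(C)O | intermediate
9 | (3R,5R,7R)-8-bromo-3,5,7-trimethyl-5-[(triethylsilyl)peroxy]oct-1-en-3-ol | BrC[C@H](C)C[C@](OO[Si](CC)(CC)CC)(C)C[C@@](C=C)(C)O | intermediate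
10 | (3R,5R,7R)-8-bromo-5-hydroperoxy-3,5,7-trimethyloct-1-en-3-ol | BrC[C@H](C)C[C@](OO)(C)C[C@@](C=C)(C)O | intermediate
11 | (3R,4aR,7aR)-3-[(2R)-3-bromo-2-methylpropyl]-3,4a-dimethyl-3,4,4a,7a-tetrahydrofuro[3,2-c][1,2]dioxin-6(7H)-one (cis-fused dioxane/lactone; C8 has the same spatial arrangement as in the target, and its descriptor is R only because of Br) | BrC[C@H](C)C[C@]1(C)C[C@@]2(C)OC(=O)C[C@H]2OO1 | intermediate
12 | phenylacetaldehyde | O=CCc1ccccc1 | starting material
13 | 2-(triphenylphosphoranylidene)propanal | CC(C=O)=P(c1ccccc1)(c1ccccc1)c1ccccc1 | starting material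
14 | (2E)-2-methyl-4-phenylbut-2-enal | O=C/C(C)=C/Cc1ccccc1 | intermediate
15 | [(2E)-5,5-dibromo-3-methylpenta-2,4-dien-1-yl]benzene | BrC(Br)=C/C(C)=C/Cc1ccccc1 | intermediate
16 | lithium (3E)-3-methyl-5-phenylpent-3-en-1-yn-1-ide | [Li]C#C/C(C)=C/Cc1ccccc1 | intermediate
17 | [(2E)-3-methylhex-2-en-4-yn-1-yl]benzene | CC#C/C(C)=C/Cc1ccccc1 | intermediate
18 | chlorobis(cyclopentadienyl)[(2E,4E)-4-methyl-6-phenylhexa-2,4-dien-2-yl]zirconium (Cp drawn σ-bonded) | CC(=C\Cc1ccccc1)/C=C(\C)[Zr](Cl)(C1C=CC=C1)C1C=CC=C1 | intermediate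
19 | [(2E,4E)-4-methyl-6-phenylhexa-2,4-dien-2-yl]zinc bromide | CC(=C\Cc1ccccc1)/C=C(\C)[Zn]Br | intermediate
20 | (3R,4aR,7aR)-3,4a-dimethyl-3-[(2S,4E,6E)-2,4,6-trimethyl-8-phenylocta-4,6-dien-1-yl]-3,4,4a,7a-tetrahydrofuro[3,2-c][1,2]dioxin-6(7H)-one | CC(=C\Cc1ccccc1)/C=C(\C)C[C@H](C)C[C@]1(C)C[C@@]2(C)OC(=O)C[C@H]2OO1 | target

## Count and risks
Total steps: 9. Longest linear sequence: 6 (steps 1, 2, 3, 4, 5, 9).

**Step 5 (most likely to fail).**
- Risk: the hydroperoxide may simply oxidise CO at palladium, or a palladium peroxide may convert the vinyl group into a methyl ketone. Silver salts, copper salts and base are left out on purpose, because they would let the hydroperoxide displace the C9 bromide.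
- The fallback sets out from 6 and comes back at 11. It brings in C1–C2 before the peroxide instead of from CO.
- Ester 6 is reduced with i-Bu2AlH to aldehyde 7 and treated in the same flask with Ph3P=CHCO2Me to give the E-enoate F1.
- Co(thd)2/O2/Et3SiH leaves the electron-poor enoate alone and gives the enoate silyl peroxide F2. Methanolysis with PPTS then gives the enoate hydroperoxide F3.
- Et2NH in CF3CH2OH triggers a reversible 6-exo peroxy-Michael addition. Its cis adduct lactonises with the C4-OH, so both rings again close in one operation and 11 is reached.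

**Step 4.**
- Risk: there is no control at C6, so half of the material is lost, and the vinyl group may be partly attacked.
- The fallback sets out from 8 and comes back at 11. It sets C6 stereospecifically.
- Catalyst-controlled, C4-OH-anchored epoxidation of the 1,1-disubstituted alkene (Hf(OtBu)4, chiral bishydroxamic acid, cumene hydroperoxide) gives the spiro-type epoxide F4.
- Perhydrolysis with ethereal H2O2 and MoO2(acac)2 opens the epoxide at the tertiary carbon with inversion to the hydroperoxy diol F5.
- The palladium/CO bicyclisation of step 5 gives the hydroxymethyl peroxylactone F6, and I2/PPh3/imidazole gives the iodomethyl peroxylactone F7.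
- Bu3SnH with Et3B/air at −20 °C removes iodine selectively over the primary bromide and delivers 11.

**Step 9.**
- Risk: a β-branched alkyl bromide and a hindered alkenylzinc couple slowly, β-hydride elimination may compete, and zerovalent palladium may attack the O–O bond.
- The fallback sets out from 11 (with 18) and comes back at 20. It reverses the polarity of the coupling.
- NaI in acetone turns 11 into the bicyclic iodide F8, and zinc dust with LiCl in THF inserts to give the alkylzinc iodide F9.
- Intermediate 18 is quenched with I2 to give the dienyl iodide F10.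
- F9 and F10 are joined with PdCl2(dppf) in THF at rt to give 20.

## Further compounds
F1 | step 5 | methyl (2E,4R,8R)-9-bromo-4-hydroxy-4,8-dimethyl-6-methylidenenon-2-enoate (E-enoate) | BrC[C@H](C)CC(=C)C[C@@](/C=C/C(=O)OC)(C)O
F2 | step 5 | methyl (2E,4R,6R,8R)-9-bromo-4-hydroxy-4,6,8-trimethyl-6-[(triethylsilyl)peroxy]non-2-enoate (enoate silyl peroxide) | BrC[C@H](C)C[C@](OO[Si](CC)(CC)CC)(C)C[C@@](/C=C/C(=O)OC)(C)O
F3 | step 5 | methyl (2E,4R,6R,8R)-9-bromo-6-hydroperoxy-4-hydroxy-4,6,8-trimethylnon-2-enoate (enoate hydroperoxide) | BrC[C@H](C)C[C@](OO)(C)C[C@@](/C=C/C(=O)OC)(C)O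
F4 | step 4 | (2R)-1-{(2S)-2-[(2R)-3-bromo-2-methylpropyl]oxiran-2-yl}-2-methylbut-3-en-2-ol (spiro-type epoxide) | BrC[C@H](C)C[C@@]1(CO1)C[C@@](C=C)(C)O
F5 | step 4 | (2R,4R)-2-[(2R)-3-bromo-2-methylpropyl]-2-hydroperoxy-4-methylhex-5-ene-1,4-diol (hydroperoxy diol) | BrC[C@H](C)C[C@](OO)(CO)C[C@@](C=C)(C)O
F6 | step 4 | (3R,4aR,7aR)-3-[(2R)-3-bromo-2-methylpropyl]-3-(hydroxymethyl)-4a-methyl-3,4,4a,7a-tetrahydrofuro[3,2-c][1,2]dioxin-6(7H)-one (hydroxymethyl peroxylactone) | BrC[C@H](C)C[C@]1(CO)C[C@@]2(C)OC(=O)C[C@H]2OO1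
F7 | step 4 | (3R,4aR,7aR)-3-[(2R)-3-bromo-2-methylpropyl]-3-(iodomethyl)-4a-methyl-3,4,4a,7a-tetrahydrofuro[3,2-c][1,2]dioxin-6(7H)-one (iodomethyl peroxylactone) | BrC[C@H](C)C[C@]1(CI)C[C@@]2(C)OC(=O)C[C@H]2OO1
F8 | step 9 | (3R,4aR,7aR)-3-[(2R)-3-iodo-2-methylpropyl]-3,4a-dimethyl-3,4,4a,7a-tetrahydrofuro[3,2-c][1,2]dioxin-6(7H)-one (bicyclic iodide) | IC[C@H](C)C[C@]1(C)C[C@@]2(C)OC(=O)C[C@H]2OO1
F9 | step 9 | {(2R)-3-[(3R,4aR,7aR)-3,4a-dimethyl-6-oxohexahydrofuro[3,2-c][1,2]dioxin-3-yl]-2-methylpropyl}zinc iodide (alkylzinc iodide) | I[Zn]C[C@H](C)C[C@]1(C)C[C@@]2(C)OC(=O)C[C@H]2OO1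
F10 | step 9 | [(2E,4E)-5-iodo-3-methylhexa-2,4-dien-1-yl]benzene (dienyl iodide) | CC(=C\Cc1ccccc1)/C=C(\C)I
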